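**Strategy.** Numbering as in elemanolides: C10 quaternary, C5 bears the acrolein unit (C4, C3, C15), C6 OAng, C7/C8 lactone fusion (C11–C13), C9 OMac. The route rests on opening the cyclohexane ring C5–C10 at C5–C6 and C8–C9. It exploits that C6 and C8 flank C7 of the γ-lactone ring: the lactone arrives as a flat butenolide whose C6 is an aldehyde and whose C8 is vinylogously acidic. In one operation a propargyl–zinc unit at C5 adds to C6 with chirality transfer and the zinc alkoxide triggers a vinylogous aldol of C8 onto aldehyde C9. Precursors: an α-quaternary propargylic mesylate aldehyde and 4-formylbutenolide.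

Key step: step 6

Descriptors: α is the ring face of the C10 methyl group, β the face of the C10 vinyl group (used only in this sense); C1=C2 is the vinyl group, C12 the lactone carbonyl; OAng = (Z)-2-methylbut-2-enoate, OMac = 2-methylprop-2-enoate.

Assumption: the iridium-catalysed tert-(hydroxy)prenylation of step 1 is taken to give the anti adduct (new OH anti to CH2OH in the zigzag chain drawn through the vinyl group), as with simple aldehydes; 6 is used as its commercial dimer, which reacts as the monomer.

Step 1
Reactants: 1 3-(trimethylsilyl)prop-2-ynal; 2 2-ethenyl-2-methyloxirane (racemic)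
Product: 3 (2R,3S)-2-ethenyl-2-methyl-5-(trimethylsilyl)pent-4-yne-1,3-diol
Conditions: [Ir(cod)Cl]2 (2.5 mol %), Tol-BINAP (5 mol %, the enantiomer that gives (2R,3S)-3), 4-cyano-3-nitrobenzoic acid (10 mol %), K3PO4 (5 mol %), i-PrOH (2 equiv), THF, 50 °C
Reagents that add atoms: none
Why: Iridium-catalysed transfer-hydrogenative tert-(hydroxy)prenylation: the iridium hydride from i-PrOH opens the racemic vinyl epoxide to an (E)-σ-allyliridium alkoxide that adds to the ynal through a closed chair transition state, so the ligand should fix C10 and the allyl geometry should place the new C5–OH anti to CH2OH.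

Step 2
Reactants: 3 (2R,3S)-2-ethenyl-2-methyl-5-(trimethylsilyl)pent-4-yne-1,3-diol
Product: 4 (2S,3S)-2-ethenyl-3-hydroxy-2-methyl-5-(trimethylsilyl)pent-4-ynal
Conditions: TEMPO (10 mol %), PhI(OAc)2 (1.1 equiv), CH2Cl2, 23 °C
Reagents that add atoms: none
Why: Oxoammonium (TEMPO) oxidation is much faster for the primary than for the secondary propargylic alcohol, and the aldehyde formed has no α-hydrogen, so it cannot epimerise.

Step 3
Reactants: 4 (2S,3S)-2-ethenyl-3-hydroxy-2-methyl-5-(trimethylsilyl)pent-4-ynal
Product: 5 (2S,3S)-2-ethenyl-2-methyl-1-oxo-5-(trimethylsilyl)pent-4-yn-3-yl methanesulfonate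
Conditions: MsCl, Et3N, CH2Cl2, −78 °C
Reagents that add atoms: methanesulfonyl chloride, CS(=O)(=O)Cl
Why: Sulfonylation of the secondary alcohol proceeds with retention at C5, and the quaternary α-carbon rules out elimination of the β-mesyloxy aldehyde.

Step 4
Reactants: 6 1,3-dihydroxypropan-2-one; 7 ethyl 2-(triphenyl-λ5-phosphanylidene)acetate
Product: 8 4-(hydroxymethyl)furan-2(5H)-one
Conditions: CH2Cl2, 23 °C, 16 h
Reagents that add atoms: none
Why: Wittig olefination of the ketone gives the γ-hydroxy enoate, whose hydroxymethyl arm cis to the ester lactonises spontaneously to the butenolide.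

Step 5
Reactants: 8 4-(hydroxymethyl)furan-2(5H)-one
Product: 9 5-oxo-2,5-dihydrofuran-3-carbaldehyde
Conditions: DMP, CH2Cl2, 0 to 23 °C; used at once
Reagents that add atoms: none
Why: Periodinane oxidation of the primary allylic alcohol under neutral conditions should give the enal without touching the base-sensitive butenolide.

Step 6
Reactants: 5 (2S,3S)-2-ethenyl-2-methyl-1-oxo-5-(trimethylsilyl)pent-4-yn-3-yl methanesulfonate; 9 5-oxo-2,5-dihydrofuran-3-carbaldehyde
Product: 11 6β-hydroxy bicyclic butenolide diol, via acyclic propargylation adduct 10 (not isolated)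
Conditions: 9 (1.5 equiv), Pd(OAc)2 (5 mol %), PPh3 (5 mol %), Et2Zn (3 equiv), THF, −78 to −20 °C, then 23 °C; aqueous NH4Cl
Reagents that add atoms: none
Why: Zerovalent palladium (formed from Pd(OAc)2, PPh3 and Et2Zn) ionises the propargylic mesylate by anti-SN2′ attack and transmetalation gives an axially chiral allenylzinc, which adds to the unhindered aldehyde of 9 through a cyclic SE2′ transition state (palladium/zinc umpolung propargylation) and so makes C5–C6. The ethylzinc alkoxide of 10 then deprotonates C8 of the butenolide, and the zinc dienolate attacks the C9 aldehyde in a 6-exo-trig vinylogous aldol addition that closes ring C5–C6–C7–C8–C9–C10 and makes C8–C9; the closest known reaction type is the zinc-alkoxide-mediated direct vinylogous aldol addition of 2(5H)-furanones to aldehydes. C5 is controlled by chirality transfer from the C5–O stereocentre of 5 (net inversion), and C6 by the anti preference of the cyclic transition state, which gives the 6β-alcohol that is corrected in steps 7 and 9. C8 and C9 are controlled by a chair transition state in which the planar butenolide keeps O8 equatorial and every ring substituent except the C10 methyl group is equatorial (O8 β, O9 α); the reversible aldol step should lead to the same, most stable isomer. The step needs the allenylzinc to prefer the aldehyde of 9 to the neopentyl aldehyde of 5, which the steric difference and the excess of 9 should secure, and γ- instead of α-attack of the dienolate, which conjugation of the product lactone should secure.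

Step 7
Reactants: 11 6β-hydroxy bicyclic butenolide diol
Product: 12 C6 ketone
Conditions: MnO2 (activated, 20 equiv), CH2Cl2, 23 °C
Reagents that add atoms: none
Why: MnO2 oxidises only allylic alcohols, so the C6 carbinol (allylic to C7=C11) should go to the ketone while the saturated C9 carbinol stays, which also tells the two hydroxyl groups apart.

Step 8
Reactants: 12 C6 ketone
Product: 13 C9 triethylsilyl ether of the C6 ketone
Conditions: Et3SiOTf, 2,6-lutidine, CH2Cl2, −78 °C
Reagents that add atoms: triethylsilyl trifluoromethanesulfonate, CC[Si](CC)(CC)OS(=O)(=O)C(F)(F)F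
Why: The silyl triflate silylates the only free (neopentyl) hydroxyl group at −78 °C faster than it enolises the ketone, which reserves O9 for the late methacrylation.

Step 9
Reactants: 13 C9 triethylsilyl ether of the C6 ketone
Product: 14 6α-alcohol
Conditions: NaBH4, CeCl3·7H2O, MeOH, −78 °C
Reagents that add atoms: none
Why: Luche 1,2-reduction: the planar fused butenolide locks the cyclohexane in the chair with the C10 methyl group axial on the α-face, so hydride should attack C6 from the β-face and give the axial 6α-alcohol.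

Step 10
Reactants: 14 6α-alcohol
Product: 17 cis-fused α-methylene lactone alcohol, via Mannich base 15 (not isolated), via trimethylammonium iodide 16 (not isolated)
Conditions: LiBH(s-Bu)3 (2.5 equiv), THF, −78 °C; CH2=NMe2+ I−, −78 to 23 °C; MeI, MeOH, 23 °C; NaHCO3, CH2Cl2/H2O, 23 °C
Reagents that add atoms: dimethyl(methylidene)ammonium iodide, C=[N+](C)C.[I-]
Why: Conjugate hydride addition to butenolide C7 from the face of H8 (anti to the C8–C9 bond, as usual for γ-substituted butenolides) should set the cis ring fusion; the lithium enolate is trapped in a Mannich reaction, and exhaustive methylation with base-induced elimination gives the α-methylene lactone.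

Step 11
Reactants: 17 cis-fused α-methylene lactone alcohol
Product: 18 C6 angelate
Conditions: angelic acid, 2,4,6-Cl3C6H2COCl, Et3N, PhMe, 23 °C; then 17, 80 °C
Reagents that add atoms: angelic acid, C/C=C(/C)C(=O)O
Why: Yamaguchi esterification through the mixed anhydride acylates the only free hydroxyl group (C6) under conditions that should not isomerise the (Z)-angeloyl group to the tigloyl group.

Step 12
Reactants: 18 C6 angelate
Product: 19 C9 alcohol with terminal alkyne
Conditions: Bu4NF, AcOH, THF, 0 to 23 °C
Reagents that add atoms: none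
Why: Buffered fluoride should cleave the O–Si bond at C9 and the C(sp)–Si bond of the alkynylsilane in one step without opening the esters.

Step 13
Reactants: 19 C9 alcohol with terminal alkyne
Product: 20 C9 methacrylate
Conditions: methacrylic anhydride, Et3N, DMAP (cat.), CH2Cl2, 23 °C
Reagents that add atoms: methacrylic anhydride, CC(=C)C(=O)OC(=O)C(C)=C
Why: DMAP-catalysed acylation of the single free, equatorial C9 hydroxyl group with the anhydride installs the methacrylate.

Step 14
Reactants: 20 C9 methacrylate
Product: 21 C15 aldehyde (C5–CH2–CHO)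
Conditions: [CpRu(MeCN)3]PF6 (5 mol %), 5,5′-bis(trifluoromethyl)-2,2′-bipyridine (5 mol %), H2O, NMP, 25 °C
Reagents that add atoms: water, O
Why: Ruthenium-vinylidene (anti-Markovnikov) hydration is specific for the terminal alkyne and turns C5–C≡CH into C5–CH2–CHO, while alkenes and esters form no vinylidene and should stay intact.

Step 15
Reactants: 21 C15 aldehyde (C5–CH2–CHO)
Product: 22 CNP0102441.1
Conditions: CH2=NMe2+ I−, Et3N, CH2Cl2, 23 °C
Reagents that add atoms: dimethyl(methylidene)ammonium iodide, C=[N+](C)C.[I-]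
Why: Mannich reaction of the aldehyde at C4 with the iminium salt and E1cB loss of dimethylamine gives the α-methylene aldehyde; no other enolisable carbonyl group competes.

**Compound list**

1 | 3-(trimethylsilyl)prop-2-ynal | C[Si](C)(C)C#CC=O | starting material
2 | 2-ethenyl-2-methyloxirane (isoprene monoxide, racemic) | CC1(C=C)CO1 | starting material
3 | (2R,3S)-2-ethenyl-2-methyl-5-(trimethylsilyl)pent-4-yne-1,3-diol | C=C[C@@](CO)(C)[C@H](O)C#C[Si](C)(C)C | intermediate
4 | (2S,3S)-2-ethenyl-3-hydroxy-2-methyl-5-(trimethylsilyl)pent-4-ynal | C=C[C@@](C=O)(C)[C@H](O)C#C[Si](C)(C)C | intermediate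
5 | (2S,3S)-2-ethenyl-2-methyl-1-oxo-5-(trimethylsilyl)pent-4-yn-3-yl methanesulfonate | C=C[C@@](C=O)(C)[C@H](OS(C)(=O)=O)C#C[Si](C)(C)C | intermediate
6 | 1,3-dihydroxypropan-2-one (commercial dimer) | OCC(=O)CO | starting material
7 | ethyl 2-(triphenyl-λ5-phosphanylidene)acetate | CCOC(=O)C=P(c1ccccc1)(c1ccccc1)c1ccccc1 | starting material
8 | 4-(hydroxymethyl)furan-2(5H)-one | OCC1=CC(=O)OC1 | intermediate
9 | 5-oxo-2,5-dihydrofuran-3-carbaldehyde (4-formylbutenolide) | O=CC1=CC(=O)OC1 | intermediate
10 | 4-[(1R,2R,3S)-3-formyl-1-hydroxy-3-methyl-2-[(trimethylsilyl)ethynyl]pent-4-en-1-yl]furan-2(5H)-one (C5/C6 anti; ethylzinc alkoxide in the flask) | C=C[C@@](C=O)(C)[C@H](C#C[Si](C)(C)C)[C@@H](O)C1=CC(=O)OC1 | intermediate (not isolated)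
11 | 6-ethenyl-4,7-dihydroxy-6-methyl-5-[(trimethylsilyl)ethynyl]-5,6,7,7a-tetrahydro-1-benzofuran-2(4H)-one; 5α-alkynyl, 6β-OH, 8β-O (lactone), 9α-OH, 10α-Me, 10β-vinyl | C=C[C@@]1(C)[C@H](C#C[Si](C)(C)C)[C@@H](O)C2=CC(=O)O[C@H]2[C@@H]1O | intermediate
12 | 6-ethenyl-7-hydroxy-6-methyl-5-[(trimethylsilyl)ethynyl]-5,6,7,7a-tetrahydro-1-benzofuran-2,4-dione; 5α-alkynyl, 8β-O, 9α-OH | C=C[C@@]1(C)[C@H](C#C[Si](C)(C)C)C(=O)C2=CC(=O)O[C@H]2[C@@H]1O | intermediate
13 | 7-O-triethylsilyl ether of 12 (9α-OSiEt3) | C=C[C@@]1(C)[C@H](C#C[Si](C)(C)C)C(=O)C2=CC(=O)O[C@H]2[C@@H]1O[Si](CC)(CC)CC | intermediate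
14 | 6-ethenyl-4-hydroxy-6-methyl-7-(triethylsilyloxy)-5-[(trimethylsilyl)ethynyl]-5,6,7,7a-tetrahydro-1-benzofuran-2(4H)-one; 6α-OH (axial), otherwise as 13 | C=C[C@@]1(C)[C@H](C#C[Si](C)(C)C)[C@H](O)C2=CC(=O)O[C@H]2[C@@H]1O[Si](CC)(CC)CC | intermediate
15 | 3-[(dimethylamino)methyl] cis-fused saturated lactone from 14 (7α-H, 8α-H; C11 epimers, of no consequence) | C=C[C@@]1(C)[C@H](C#C[Si](C)(C)C)[C@H](O)[C@H]2C(CN(C)C)C(=O)O[C@H]2[C@@H]1O[Si](CC)(CC)CC | intermediate (not isolated)
16 | trimethylammonium iodide of 15 | C=C[C@@]1(C)[C@H](C#C[Si](C)(C)C)[C@H](O)[C@H]2C(C[N+](C)(C)C)C(=O)O[C@H]2[C@@H]1O[Si](CC)(CC)CC.[I-] | intermediate (not isolated)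
17 | 6-ethenyl-4-hydroxy-6-methyl-3-methylidene-7-(triethylsilyloxy)-5-[(trimethylsilyl)ethynyl]hexahydro-1-benzofuran-2(3H)-one; 5α-alkynyl, 6α-OH, 7α-H, 8α-H, 9α-OSiEt3 | C=C[C@@]1(C)[C@H](C#C[Si](C)(C)C)[C@H](O)[C@H]2C(=C)C(=O)O[C@H]2[C@@H]1O[Si](CC)(CC)CC | intermediate
18 | 6α-O-angelate [(2Z)-2-methylbut-2-enoate] of 17 | C=C[C@@]1(C)[C@H](C#C[Si](C)(C)C)[C@H](OC(=O)/C(C)=C\C)[C@H]2C(=C)C(=O)O[C@H]2[C@@H]1O[Si](CC)(CC)CC | intermediate
19 | 6-ethenyl-5-ethynyl-7-hydroxy-6-methyl-3-methylidene-2-oxooctahydro-1-benzofuran-4-yl (2Z)-2-methylbut-2-enoate; 9α-OH, terminal alkyne at C5 | C=C[C@@]1(C)[C@H](C#C)[C@H](OC(=O)/C(C)=C\C)[C@H]2C(=C)C(=O)O[C@H]2[C@@H]1O | intermediate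
20 | 9α-O-methacrylate (2-methylprop-2-enoate) of 19 | C=C[C@@]1(C)[C@H](C#C)[C@H](OC(=O)/C(C)=C\C)[C@H]2C(=C)C(=O)O[C@H]2[C@@H]1OC(=O)C(=C)C | intermediate
21 | analogue of 20 with a 2-oxoethyl group (CH2–CHO) at C5 in place of ethynyl | C=C[C@@]1(C)[C@H](CC=O)[C@H](OC(=O)/C(C)=C\C)[C@H]2C(=C)C(=O)O[C@H]2[C@@H]1OC(=O)C(=C)C | intermediate
22 | CNP0102441.1: 6α-angeloyloxy-9α-methacryloyloxy-15-oxoelema-1,3,11(13)-trien-12,8β-olide (descriptors as defined above) | C=C[C@@]1(C)[C@H](C(=C)C=O)[C@H](OC(=O)/C(C)=C\C)[C@H]2C(=C)C(=O)O[C@H]2[C@@H]1OC(=O)C(=C)C | target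

**Step count and risks**

Total step count: 15. Longest linear sequence: 13 steps (steps 1–3 and 6–15); steps 4–5 make the second fragment.

Steps most likely to fail:

Step 6. The allenylzinc may add to the hindered aldehyde of 5, butenolide 9 may self-condense before the ring closes, or the ethylzinc alkoxide may be too weak a base to start the vinylogous aldol; the C9 carbinol may also form with poor facial selectivity. Fallback: from 5 and 9 the propargylation is run with Pd(dppf)Cl2 (5 mol %) and InI in THF/HMPA (transient allenylindium, same stereochemical course); i-Pr2NEt and t-BuMe2SiOTf are then added to the same flask at −78 °C. This silylates O6, turns the butenolide into its 2-silyloxyfuran and closes the ring by a silyl-triflate-promoted vinylogous Mukaiyama aldol addition to the bis(silyl ether) F1. HF·pyridine in THF then returns the route to 11.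

Step 10. The hydride may add to C7 from the β-face (trans ring fusion) because the axial C6 alkoxide shields the α-face, or it may attack the lactone carbonyl instead of C7. Fallback: from 14, electron-transfer reduction with SmI2, H2O and Et3N in THF should give the saturated cis-fused lactone F2, the C7 carbanion being protonated on the face of H8 next to the samarium-bound C6 hydroxyl group. F2 is then α-methylenated separately (LiN(SiMe3)2, CH2=NMe2+ I−; MeI; NaHCO3), which returns the route to 17.

Step 11. Acylation of the axial C6 alcohol, which is syn-axial to the C10 methyl group, may be so slow that the angeloyl group isomerises to tigloyl or the α-methylene lactone is consumed by amine addition. Fallback: from 17, the small acid 2-[bis(2,2,2-trifluoroethoxy)phosphoryl]propanoic acid is coupled (DCC, DMAP, CH2Cl2) to give the phosphonate ester F3. A Still–Gennari olefination with acetaldehyde (KN(SiMe3)2, 18-crown-6, THF, −78 °C) then builds the (Z)-2-methylbut-2-enoate on the molecule and returns the route to 18.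

Further compounds
F1 | step 6 | 4,7-bis(tert-butyldimethylsilyl) ether of 11 (6β-OSi, 9α-OSi) | C=C[C@@]1(C)[C@H](C#C[Si](C)(C)C)[C@@H](O[Si](C)(C)C(C)(C)C)C2=CC(=O)O[C@H]2[C@@H]1O[Si](C)(C)C(C)(C)C
F2 | step 10 | cis-fused saturated lactone from 14 (7α-H, 8α-H, C11 is CH2) | C=C[C@@]1(C)[C@H](C#C[Si](C)(C)C)[C@H](O)[C@H]2CC(=O)O[C@H]2[C@@H]1O[Si](CC)(CC)CC
F3 | step 11 | 6α-O-{2-[bis(2,2,2-trifluoroethoxy)phosphoryl]propanoate} of 17 | C=C[C@@]1(C)[C@H](C#C[Si](C)(C)C)[C@H](OC(=O)C(C)P(=O)(OCC(F)(F)F)OCC(F)(F)F)[C@H]2C(=C)C(=O)O[C@H]2[C@@H]1O[Si](CC)(CC)CC
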